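**Retrosynthetic overview**

1. Locants: unprimed = phloroglucinol half (ring A), primed = pentaoxygenated half (ring B). The route rests on ring B, a hexasubstituted benzene in which C4a' carries carbon (C4') and C5', C6', C7', C8' and C8a' all carry oxygen. It maps onto dimethyl squarate (C6', C7', C8', C8a') plus a 1-ethoxyalkenyl unit (C5', C4a') that already carries C4' and its aryl group.
2. Last disconnections: global O-dealkylation, then C3'–C4' and O1'–C2' by [4+2] annulation of the ring B ortho-quinone methide with the enolate of the ring A lactone-3-acetic acid. A carbene-bound (azolium) enolate is used rather than an isothiourea-bound one, because the acyl donor is alkyl-substituted and both lactones of the target are 3,4-cis.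
3. The ring A lactone comes from the same annulation of the ring A methide with monobenzyl succinate, so succinate supplies C2–C3–C3'–C2'. The two halves have opposite absolute sense (3R,4S against 3'S,4'R), hence antipodal catalysts.
4. The ring B methide comes from Ag2O dehydrogenation of a benzylphenol. That phenol comes from thermal 4π opening and 6π closure of a 4-alkenylcyclobutenone, made from squarate and an alkenyllithium released by tin–lithium exchange.
5. Order of ring formation: ring B benzene (step 4), ring A lactone (step 8), ring B lactone (step 10).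

Key step: step 4

Assumption: the absolute sense of induction of the aminoindanol-derived triazolium catalysts on these two methides is assigned by analogy with their endo hetero-Diels–Alder reactions of enones. Both antipodes are commercial, so if a model run shows the opposite sense they are exchanged between steps 8 and 10.

**Route**

Step 1
Reactants: 1 ethoxyacetylene; 2 4-methoxybenzyl bromide
Product: 4 1-(3-ethoxyprop-2-yn-1-yl)-4-methoxybenzene, via lithium ethoxyacetylide 3 (not isolated)
Conditions: n-BuLi, THF, −78 °C; then 2, DMPU, −78 °C → rt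
Reagents that add atoms: n-butyllithium, [Li]CCCC (lithium in 3 only)
Why: SN2 alkylation of a lithium alkoxyacetylide by a reactive benzylic bromide in THF with a dipolar cosolvent is standard ynol ether chemistry and puts the whole C5'–C4a'–C4'–aryl chain into one compound.

Step 2
Reactants: 4 1-(3-ethoxyprop-2-yn-1-yl)-4-methoxybenzene
Product: 5 (E)-tributyl[1-ethoxy-3-(4-methoxyphenyl)prop-1-en-1-yl]stannane
Conditions: Bu3SnH, Pd(PPh3)4 (2 mol %), THF, 0 °C → rt; Et3N-deactivated silica
Reagents that add atoms: tributyltin hydride, CCCC[SnH](CCCC)CCCC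
Why: Hydrostannation of 1-alkoxyalkynes catalysed by zerovalent palladium is a syn addition that places tin on the oxygen-bearing carbon, so H and Sn end up cis and CH2Ar cis to OEt, the geometry wanted in 9.

Step 3
Reactants: 5 (E)-tributyl[1-ethoxy-3-(4-methoxyphenyl)prop-1-en-1-yl]stannane; 6 dimethyl squarate
Product: 9 (±)-4-[(Z)-1-ethoxy-3-(4-methoxyphenyl)prop-1-en-1-yl]-2,3,4-trimethoxycyclobut-2-en-1-one, via vinyllithium 7 (not isolated), via lithium alkoxide 8 (not isolated)
Conditions: n-BuLi, THF, −78 °C, 20 min; cannulated into 6, THF, −78 °C; MeOTf, −78 → 0 °C; aq NaHCO3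
Reagents that add atoms: n-butyllithium, [Li]CCCC (lithium in 7 and 8 only); methyl trifluoromethanesulfonate, COS(=O)(=O)C(F)(F)F
Why: Tin–lithium exchange at −78 °C releases the α-ethoxyalkenyllithium with retention and without a base ever meeting the doubly activated benzylic/allylic CH2 (which direct deprotonation of the parent enol ether would attack first); 1,2-addition of organolithiums to dimethyl squarate is the standard entry to 4-substituted cyclobutenones, O-methylation of the tertiary alkoxide caps the future O6', and the new quaternary centre is racemic and is lost in step 4.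

Step 4
Reactants: 9 (±)-4-[(Z)-1-ethoxy-3-(4-methoxyphenyl)prop-1-en-1-yl]-2,3,4-trimethoxycyclobut-2-en-1-one
Product: 12 3-ethoxy-4,5,6-trimethoxy-2-(4-methoxybenzyl)phenol, via dienylketene 10 (not isolated), via cyclohexadienone 11 (not isolated)
Conditions: degassed toluene (0.02 M), 110 °C, base-washed glassware
Reagents that add atoms: none
Why: Heat breaks the C1–C4 bond of the cyclobutenone in a conrotatory 4π electrocyclic opening in which the C4 methoxy group, the stronger donor, turns outward and the alkenyl group inward, so that in dienylketene 10 the ketene carbon lies next to the enol ether terminus. A thermal 6π electrocyclisation (closure of the six-membered carbocycle, ketene carbon onto the CH terminus) then forms the C4a'–C8a' bond and gives dienone 11, whose single sp3 carbon bears H and the 4-methoxybenzyl group, and aromatisation drives its enolisation to phenol 12. The closest known reaction type is the thermal ring expansion of 4-alkenylcyclobutenones derived from squarate esters, the alkenyl branch of the Moore rearrangement. No stereocentre survives, since C4 of 9 and the sp3 carbon of 11 both become sp2. The step needs only torquoselectivity and regioselectivity, which are secured by the outward preference of the alkoxy group and by connectivity, while the Z geometry of 9 keeps H rather than CH2Ar on the inside of the closing triene. Because O6' was capped in step 3, the only free hydroxyl of 12 is the one born from the ketene carbonyl, the future O1', ortho to the benzyl group.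

Step 5
Reactants: 12 3-ethoxy-4,5,6-trimethoxy-2-(4-methoxybenzyl)phenol
Product: 13 (6E)-5-ethoxy-2,3,4-trimethoxy-6-(4-methoxybenzylidene)cyclohexa-2,4-dien-1-one (ring B ortho-quinone methide, drawn in the reactive geometry with aryl anti to C=O)
Conditions: Ag2O (3 equiv), 4 Å MS, dry Et2O, rt, dark; filtration through Celite, used without chromatography
Reagents that add atoms: none
Why: Ag2O dehydrogenation of electron-rich 2-benzylphenols bearing a para alkoxy group is a known route to isolable aryl-substituted ortho-quinone methides, here stabilised by the vinylogous-ester alkoxy groups at C5' and C7' and by the 4-methoxyphenyl group, while the sieves take up the water that could add back.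

Step 6
Reactants: 14 2-hydroxy-4,6-dimethoxybenzaldehyde; 15 4-methoxyphenylmagnesium bromide
Product: 16 (±)-2-[hydroxy(4-methoxyphenyl)methyl]-3,5-dimethoxyphenol
Conditions: 15 (2.2 equiv), THF, 0 °C → rt; aq NH4Cl
Reagents that add atoms: none
Why: Grignard addition to a salicylaldehyde, the first equivalent being consumed by the phenol; the carbinol centre is racemic and disappears in step 7.

Step 7
Reactants: 16 (±)-2-[hydroxy(4-methoxyphenyl)methyl]-3,5-dimethoxyphenol
Product: 17 (6E)-3,5-dimethoxy-6-(4-methoxybenzylidene)cyclohexa-2,4-dien-1-one (ring A ortho-quinone methide)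
Conditions: 4 Å MS, toluene, 90 °C; filtered and concentrated, no silica
Reagents that add atoms: none
Why: Thermal 1,4-dehydration of an ortho-hydroxybenzhydrol is a standard preparation of stabilised ortho-quinone methides, and both ring methoxy groups of 17 are conjugated with the carbonyl, which together with the 4-methoxyphenyl group makes ionisation easy and the product persistent.

Step 8
Reactants: 18 4-(benzyloxy)-4-oxobutanoic acid (monobenzyl succinate); 17 ring A ortho-quinone methide
Product: 20 benzyl 2-[(3S,4S)-5,7-dimethoxy-4-(4-methoxyphenyl)-2-oxochroman-3-yl]acetate (3,4-cis), via acyl imidazole 19 (not isolated)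
Conditions: 18, CDI, THF, rt, 1 h; then 17, (5aR,10bS)-2-mesityl-5a,10b-dihydro-4H,6H-indeno[2,1-b][1,2,4]triazolo[4,3-d][1,4]oxazin-2-ium tetrafluoroborate (10 mol %), iPr2NEt (20 mol %), 4 Å MS, THF–toluene, rt
Reagents that add atoms: 1,1'-carbonyldiimidazole, O=C(n1ccnc1)n1ccnc1 (imidazolyl group in 19 only)
Why: Carbene-catalysed formal [4+2] annulation (azolium enolate Michael addition–lactonisation), known for acyl imidazoles and saturated acids with stabilised ortho-quinone methides: the carbene displaces imidazole from 19, the acyl azolium is deprotonated to its Z enolate, this adds through the face left open by the indane unit to the methide carbon of E-configured 17 in the compact endo arrangement that gives 3,4-cis lactones, so C3 and C4 (both S in 20) are set together, and acylation of the released phenoxide closes the ring and frees the catalyst.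

Step 9
Reactants: 20 benzyl 2-[(3S,4S)-5,7-dimethoxy-4-(4-methoxyphenyl)-2-oxochroman-3-yl]acetate
Product: 21 2-[(3S,4S)-5,7-dimethoxy-4-(4-methoxyphenyl)-2-oxochroman-3-yl]acetic acid
Conditions: H2 (1 atm), 10% Pd/C, EtOAc, rt
Reagents that add atoms: none
Why: Neutral hydrogenolysis of the benzyl ester leaves the aryl lactone, the aryl ethers and the base-sensitive cis C3 centre untouched.

Step 10
Reactants: 21 2-[(3S,4S)-5,7-dimethoxy-4-(4-methoxyphenyl)-2-oxochroman-3-yl]acetic acid; 13 ring B ortho-quinone methide
Product: 23 (3R,3'S,4S,4'R)-5'-ethoxy-5,6',7,7',8'-pentamethoxy-4,4'-bis(4-methoxyphenyl)-[3,3'-bichromane]-2,2'-dione, via acyl imidazole 22 (not isolated)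
Conditions: 21, CDI, THF, rt, 1 h; then 13 (1.3 equiv), (5aS,10bR)-2-mesityl-5a,10b-dihydro-4H,6H-indeno[2,1-b][1,2,4]triazolo[4,3-d][1,4]oxazin-2-ium tetrafluoroborate (20 mol %), iPr2NEt (30 mol %), 4 Å MS, toluene, rt
Reagents that add atoms: 1,1'-carbonyldiimidazole, O=C(n1ccnc1)n1ccnc1 (imidazolyl group in 22 only)
Why: The same carbene-catalysed azolium enolate Michael addition–lactonisation: only the CH2 next to the acyl azolium is acidified, so the enolate forms at C3' and not at C3; the antipodal catalyst opens the opposite enolate face and the endo arrangement with E-configured 13 sets C3' (S) and C4' (R) cis to each other, so the catalyst also decides C3' relative to C3, and the imidazole-buffered medium is too weakly basic to epimerise the cis lactones.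

Step 11
Reactants: 23 (3R,3'S,4S,4'R)-5'-ethoxy-5,6',7,7',8'-pentamethoxy-4,4'-bis(4-methoxyphenyl)-[3,3'-bichromane]-2,2'-dione
Product: 24 (3R,3'S,4S,4'R)-5,5',6',7,7',8'-hexahydroxy-4,4'-bis(4-hydroxyphenyl)-[3,3'-bichromane]-2,2'-dione (target)
Conditions: BBr3 (20 equiv), CH2Cl2, −78 °C → rt, argon; degassed H2O, 0 °C; extraction with EtOAc in the presence of ascorbic acid
Reagents that add atoms: none
Why: BBr3 cleavage of aryl methyl and ethyl ethers spares dihydrocoumarin lactones and runs under acidic conditions that should not enolise C3 or C3'; any acyl shift between O1 and O5 (or O1' and O5') would be degenerate because each deprotected ring is symmetric about its C4a–C7 axis, and air is excluded because the tetrahydroxyarene oxidises easily.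

**Compound list**

1 | ethoxyacetylene | C#COCC | starting material
2 | 4-methoxybenzyl bromide | COc1ccc(CBr)cc1 | starting material
3 | lithium ethoxyacetylide | [Li]C#COCC | intermediate
4 | 1-(3-ethoxyprop-2-yn-1-yl)-4-methoxybenzene | CCOC#CCc1ccc(OC)cc1 | intermediate
5 | (E)-tributyl[1-ethoxy-3-(4-methoxyphenyl)prop-1-en-1-yl]stannane | CCCC[Sn](CCCC)(CCCC)/C(OCC)=C/Cc1ccc(OC)cc1 | intermediate
6 | dimethyl squarate | COC1=C(OC)C(=O)C1=O | starting material
7 | (Z)-1-ethoxy-3-(4-methoxyphenyl)prop-1-en-1-yllithium | [Li]/C(OCC)=C/Cc1ccc(OC)cc1 | intermediate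
8 | lithium alkoxide of the squarate adduct (racemic) | [Li+].[O-]C1(/C(OCC)=C/Cc2ccc(OC)cc2)C(OC)=C(OC)C1=O | intermediate
9 | (±)-4-[(Z)-1-ethoxy-3-(4-methoxyphenyl)prop-1-en-1-yl]-2,3,4-trimethoxycyclobut-2-en-1-one | COC1(/C(OCC)=C/Cc2ccc(OC)cc2)C(OC)=C(OC)C1=O | intermediate
10 | dienylketene from 4π opening | O=C=C(OC)/C(OC)=C(OC)\C(OCC)=C\Cc1ccc(OC)cc1 | intermediate
11 | (±)-5-ethoxy-2,3,4-trimethoxy-6-(4-methoxybenzyl)cyclohexa-2,4-dien-1-one | O=C1C(OC)=C(OC)C(OC)=C(OCC)C1Cc1ccc(OC)cc1 | intermediate
12 | 3-ethoxy-4,5,6-trimethoxy-2-(4-methoxybenzyl)phenol | CCOc1c(OC)c(OC)c(OC)c(O)c1Cc1ccc(OC)cc1 | intermediate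
13 | (6E)-5-ethoxy-2,3,4-trimethoxy-6-(4-methoxybenzylidene)cyclohexa-2,4-dien-1-one | O=C1C(OC)=C(OC)C(OC)=C(OCC)/C1=C\c1ccc(OC)cc1 | intermediate
14 | 2-hydroxy-4,6-dimethoxybenzaldehyde | O=Cc1c(O)cc(OC)cc1OC | starting material
15 | 4-methoxyphenylmagnesium bromide | COc1ccc([Mg]Br)cc1 | starting material
16 | (±)-2-[hydroxy(4-methoxyphenyl)methyl]-3,5-dimethoxyphenol | COc1ccc(cc1)C(O)c1c(O)cc(OC)cc1OC | intermediate
17 | (6E)-3,5-dimethoxy-6-(4-methoxybenzylidene)cyclohexa-2,4-dien-1-one | O=C1C=C(OC)C=C(OC)/C1=C\c1ccc(OC)cc1 | intermediate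
18 | 4-(benzyloxy)-4-oxobutanoic acid | OC(=O)CCC(=O)OCc1ccccc1 | starting material
19 | benzyl 4-(imidazol-1-yl)-4-oxobutanoate | O=C(CCC(=O)OCc1ccccc1)n1ccnc1 | intermediate
20 | benzyl 2-[(3S,4S)-5,7-dimethoxy-4-(4-methoxyphenyl)-2-oxochroman-3-yl]acetate | O=C1Oc2cc(OC)cc(OC)c2[C@H](c2ccc(OC)cc2)[C@@H]1CC(=O)OCc1ccccc1 | intermediate
21 | 2-[(3S,4S)-5,7-dimethoxy-4-(4-methoxyphenyl)-2-oxochroman-3-yl]acetic acid | O=C1Oc2cc(OC)cc(OC)c2[C@H](c2ccc(OC)cc2)[C@@H]1CC(=O)O | intermediate
22 | acyl imidazole of 21 | O=C1Oc2cc(OC)cc(OC)c2[C@H](c2ccc(OC)cc2)[C@@H]1CC(=O)n1ccnc1 | intermediate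
23 | (3R,3'S,4S,4'R)-5'-ethoxy-5,6',7,7',8'-pentamethoxy-4,4'-bis(4-methoxyphenyl)-[3,3'-bichromane]-2,2'-dione | O=C1Oc2cc(OC)cc(OC)c2[C@H](c2ccc(OC)cc2)[C@@H]1[C@H]1C(=O)Oc2c(OC)c(OC)c(OC)c(OCC)c2[C@H]1c1ccc(OC)cc1 | intermediate
24 | (3R,3'S,4S,4'R)-5,5',6',7,7',8'-hexahydroxy-4,4'-bis(4-hydroxyphenyl)-[3,3'-bichromane]-2,2'-dione | O=C1Oc2cc(O)cc(O)c2[C@H](c2ccc(O)cc2)[C@@H]1[C@H]1C(=O)Oc2c(O)c(O)c(O)c(O)c2[C@H]1c1ccc(O)cc1 | target

**Step count**

Total steps: 11. Longest linear sequence: 7 (steps 1, 2, 3, 4, 5, 10, 11).

**Steps most likely to fail**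

**Step 10.**
- What may go wrong: C–C bond formation may be slow, because a β-branched enolate has to reach a methide carbon flanked by the peri ethoxy group. The catalyst may be mismatched with the resident C3/C4 centres. Long reaction times may let the kinetic cis lactones drift to trans by epimerisation at C3 and C3'.
- Fallback: it sets out from 22 (with 13) and comes back at 23. It takes control of C3 and C3' away from the annulation.
- The union is run under forcing conditions (same antipode of catalyst, DBU 1 equiv, toluene, 50 °C). Only C4' is then asked of the catalyst, and the product would be the bislactone as a mixture of C3/C3' epimers F1.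
- LiHMDS (2.5 equiv, THF, −78 °C, argon) would erase both α-centres in the dilithium bis-enolate F2.
- Inverse quench into AcOH/THF at −78 °C should protonate each enolate carbon on the face away from its pseudoaxial neighbouring aryl group. This places the C3–C3' bond cis to both aryl groups and gives 23. The same operation would repair any loss of cis geometry carried over from step 8.

**Step 3.**
- What may go wrong: proton transfer from the benzylic/allylic CH2 of one molecule to the carbanion of another may quench the alkenyllithium before it meets the squarate. O-methylation of the hindered alkoxide may stay incomplete.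
- Fallback: it sets out from 6 and comes back at 12. It removes the acidic CH2 from the organolithium.
- Ethyl vinyl ether and t-BuLi (THF, −78 → 0 °C) give 1-ethoxyvinyllithium F3. Addition to 6 gives the lithium alkoxide F4, and MeOTf gives 4-(1-ethoxyvinyl)-2,3,4-trimethoxycyclobut-2-en-1-one F5.
- The same thermal ring expansion, through the dienylketene F6 and the cyclohexadienone F7, should give 3-ethoxy-4,5,6-trimethoxyphenol F8, whose only free ring position is C4a'.
- Friedel–Crafts benzylation of that position with 4-methoxybenzyl alcohol (Sc(OTf)3 cat., CH2Cl2, 0 °C) gives 12.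

**Step 5.**
- What may go wrong: the oxidation may be diverted to the para-quinone with loss of the O6' methyl group. The methide may also be hydrated or may dimerise while it is handled.
- Fallback: it sets out from 12 and comes back at 24. It uses the para path on purpose.
- PhI(OAc)2 in MeCN–H2O (0 °C) performs the oxidative demethylation to 2-ethoxy-5,6-dimethoxy-3-(4-methoxybenzyl)-1,4-benzoquinone F9.
- Et3N tautomerises this benzylquinone to the 4-hydroxy ortho-quinone methide F10 in the flask that already holds 22 and the catalyst of step 10. The methide is therefore never isolated, and the annulation would give the 6'-hydroxy bislactone F11.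
- BBr3 as in step 11 gives 24.

**Further compounds**

F1 | step 10 | (4S,4'R)-5'-ethoxy-5,6',7,7',8'-pentamethoxy-4,4'-bis(4-methoxyphenyl)-[3,3'-bichromane]-2,2'-dione, mixture of C3/C3' epimers | O=C1Oc2cc(OC)cc(OC)c2[C@H](c2ccc(OC)cc2)C1C1C(=O)Oc2c(OC)c(OC)c(OC)c(OCC)c2[C@H]1c1ccc(OC)cc1
F2 | step 10 | dilithium bis-enolate of F1 | [Li+].[Li+].[O-]C1Oc2cc(OC)cc(OC)c2[C@H](c2ccc(OC)cc2)C=1C1=C([O-])Oc2c(OC)c(OC)c(OC)c(OCC)c2[C@H]1c1ccc(OC)cc1
F3 | step 3 | 1-ethoxyvinyllithium | [Li]C(=C)OCC
F4 | step 3 | lithium alkoxide from F3 and 6 (racemic) | [Li+].[O-]C1(C(=C)OCC)C(OC)=C(OC)C1=O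
F5 | step 3 | (±)-4-(1-ethoxyvinyl)-2,3,4-trimethoxycyclobut-2-en-1-one | COC1(C(=C)OCC)C(OC)=C(OC)C1=O
F6 | step 3 | dienylketene from F5 | O=C=C(OC)/C(OC)=C(OC)\C(=C)OCC
F7 | step 3 | 5-ethoxy-2,3,4-trimethoxycyclohexa-2,4-dien-1-one | O=C1C(OC)=C(OC)C(OC)=C(OCC)C1
F8 | step 3 | 3-ethoxy-4,5,6-trimethoxyphenol | CCOc1cc(O)c(OC)c(OC)c1OC
F9 | step 5 | 2-ethoxy-5,6-dimethoxy-3-(4-methoxybenzyl)-1,4-benzoquinone | O=C1C(OC)=C(OC)C(=O)C(OCC)=C1Cc1ccc(OC)cc1
F10 | step 5 | (6E)-5-ethoxy-4-hydroxy-2,3-dimethoxy-6-(4-methoxybenzylidene)cyclohexa-2,4-dien-1-one | O=C1C(OC)=C(OC)C(O)=C(OCC)/C1=C\c1ccc(OC)cc1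
F11 | step 5 | (3R,3'S,4S,4'R)-5'-ethoxy-6'-hydroxy-5,7,7',8'-tetramethoxy-4,4'-bis(4-methoxyphenyl)-[3,3'-bichromane]-2,2'-dione | O=C1Oc2cc(OC)cc(OC)c2[C@H](c2ccc(OC)cc2)[C@@H]1[C@H]1C(=O)Oc2c(OC)c(OC)c(O)c(OCC)c2[C@H]1c1ccc(OC)cc1
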